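**Plan**
Labels: C7 is the benzylic carbinol carbon, C8 the ether-bearing carbon, C9 its methyl; ring A is the 3,4-dimethoxyphenyl ring, ring B the benzoate ring.
Retrosynthesis: the C7–C1 bond to ring A is cut first (aryl Grignard plus α-aryloxy aldehyde), then the C8–O bond to ring B (phenol plus lactate). The feature used is that carbinol C7, which carries ring A, lies directly beside the oxygenated stereocentre C8, so C8 and its ether oxygen can direct the creation of C7 and of the C7–ring A bond in one event.
Forward: methyl vanillate 1 and methyl (R)-lactate 2 are joined to diester 3 (O–C8 bond); bromoveratrole 4 is turned into Grignard reagent 5; 3 is half-reduced through aluminium hemiacetal 6 to aldehyde 7; 5 adds to 7 and alkoxide 8 gives target 9 on work-up. The chain stays acyclic; no ring is formed.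
Stereochemistry: C8 (S) comes from the chiral pool, the (R)-lactate centre being inverted in the Mitsunobu step; C7 (S) is set relative to C8 by Cram-chelate control in the aryl addition (threo).

Key step: step 4

Remark: methyl (R)-lactate is taken as a commercial chiral-pool ester of high enantiomeric purity.

Step 1
Reactants: 1 methyl vanillate; 2 methyl (R)-lactate
Product: 3 methyl 3-methoxy-4-{[(2S)-1-methoxy-1-oxopropan-2-yl]oxy}benzoate
Conditions: PPh3, DIAD, THF, 0 °C to rt
Reagents that add atoms: none
Why: Mitsunobu etherification, in which the acidic phenol of 1 (para ester, pKa about 8) displaces the activated secondary carbinol of 2 in an SN2 step, so the (R)-lactate centre should be inverted cleanly to the (S)-aryl ether that becomes C8 while both methyl esters stay inert.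

Step 2
Reactants: 4 bromoveratrole (4-bromo-1,2-dimethoxybenzene)
Product: 5 3,4-dimethoxyphenylmagnesium bromide
Conditions: Mg turnings, cat. I2, THF, 45 °C then rt; kept as a titrated solution of about 1 M
Reagents that add atoms: magnesium, [Mg]
Why: Grignard formation by direct insertion of magnesium metal into the aryl C–Br bond, routine for electron-rich aryl bromides in THF and harmless to the two methyl ethers; no stereocentre is involved.

Step 3
Reactants: 3 methyl 3-methoxy-4-{[(2S)-1-methoxy-1-oxopropan-2-yl]oxy}benzoate
Product: 7 methyl 3-methoxy-4-{[(2S)-1-oxopropan-2-yl]oxy}benzoate, via aluminium hemiacetal 6 (not isolated)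
Conditions: i-Bu2AlH (1.05 equiv, toluene solution), CH2Cl2, –78 °C; then aq KNaC4H4O6 (potassium sodium tartrate), –78 °C to rt; crude aldehyde used at once
Reagents that add atoms: none
Why: Low-temperature half-reduction of an ester with i-Bu2AlH, in which one hydride adds to the inductively activated α-aryloxy ester, hemiacetal 6 is held as a chelate with the C8 oxygen until hydrolysis so that aldehyde 7 appears only on work-up, the conjugated electron-rich benzoate reacts more slowly and should survive one equivalent at –78 °C, and C8 is left untouched provided the aldehyde is kept cold, not chromatographed and used immediately.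

Step 4
Reactants: 7 methyl 3-methoxy-4-{[(2S)-1-oxopropan-2-yl]oxy}benzoate; 5 3,4-dimethoxyphenylmagnesium bromide
Product: 9 methyl 4-{[(1S,2S)-1-(3,4-dimethoxyphenyl)-1-hydroxypropan-2-yl]oxy}-3-methoxybenzoate, via bromomagnesium alkoxide 8 (not isolated)
Conditions: 7, MgBr2·OEt2 (2 equiv), CH2Cl2, –78 °C, 30 min; then 5 (1.3 equiv, concentrated THF solution, slow addition), –78 °C; sat. aq NH4Cl
Reagents that add atoms: none
Why: MgBr2 first ties the aldehyde oxygen and the C8 aryl ether oxygen of 7, backed by the neighbouring ortho-methoxy group of ring B, into a five-membered Cram chelate, and the aryl group of 5 is then delivered to the activated carbonyl carbon in a polar 1,2-addition that gives alkoxide 8 and, after protonation, carbinol 9. The closest known reaction type is the chelation-controlled addition of Grignard reagents to α-alkoxy aldehydes. No ring is closed; the only skeletal bond made is C7–C1 of ring A. The new centre C7 is controlled by the resident C8 centre (1,2-induction): in the rigid chelate the C9 methyl blocks one carbonyl face, so the aryl should enter on the Si face beside the C8 hydrogen, and (8S) then leads to (7S), the threo isomer. The step needs threo over erythro selectivity, which requires the chelate to outrun the polar Felkin–Anh pathway and is supported by the bidentate aryloxy/methoxy donor set, pre-complexation in weakly coordinating CH2Cl2 and slow addition of a concentrated reagent solution at –78 °C. It also needs the aldehyde to react before the methyl benzoate and before C8 can enolise, which the large rate difference between an aldehyde and an electron-rich ester toward an arylmagnesium at –78 °C should provide.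

**Compound list**
1 | methyl vanillate (methyl 4-hydroxy-3-methoxybenzoate) | COC(=O)c1ccc(O)c(OC)c1 | starting material
2 | methyl (R)-lactate (methyl (2R)-2-hydroxypropanoate) | C[C@@H](O)C(=O)OC | starting material
3 | methyl 3-methoxy-4-{[(2S)-1-methoxy-1-oxopropan-2-yl]oxy}benzoate | COC(=O)c1ccc(O[C@@H](C)C(=O)OC)c(OC)c1 | intermediate
4 | bromoveratrole (4-bromo-1,2-dimethoxybenzene) | COc1ccc(Br)cc1OC | starting material
5 | 3,4-dimethoxyphenylmagnesium bromide | COc1ccc([Mg]Br)cc1OC | intermediate
6 | aluminium hemiacetal, not isolated: methyl 4-{[(2S)-1-[(diisobutylalumanyl)oxy]-1-methoxypropan-2-yl]oxy}-3-methoxybenzoate (hemiacetal carbon unassigned) | COC(=O)c1ccc(O[C@@H](C)C(OC)O[Al](CC(C)C)CC(C)C)c(OC)c1 | intermediate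
7 | methyl 3-methoxy-4-{[(2S)-1-oxopropan-2-yl]oxy}benzoate | COC(=O)c1ccc(O[C@@H](C)C=O)c(OC)c1 | intermediate
8 | bromomagnesium alkoxide, not isolated: bromomagnesium (1S,2S)-1-(3,4-dimethoxyphenyl)-2-[2-methoxy-4-(methoxycarbonyl)phenoxy]propan-1-olate | COC(=O)c1ccc(O[C@@H](C)[C@@H](O[Mg]Br)c2ccc(OC)c(OC)c2)c(OC)c1 | intermediate
9 | methyl 4-{[(1S,2S)-1-(3,4-dimethoxyphenyl)-1-hydroxypropan-2-yl]oxy}-3-methoxybenzoate | COC(=O)c1ccc(O[C@@H](C)[C@@H](O)c2ccc(OC)c(OC)c2)c(OC)c1 | target

**Step count**
Total: 4 steps. Longest linear sequence: 3 steps (1 to 3 to 7 to 9; steps 1, 3 and 4), with the one-step preparation of 5 as the convergent branch.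

**Steps most likely to fail**

Step 4. The risk is poor facial selectivity. The aryl ether oxygen is a weak donor and THF from the reagent solution competes for magnesium, so the polar Felkin–Anh pathway may leak in and erode the threo preference; some enolisation at C8 is also conceivable. The fallback sets C7 by hydride delivery instead of by aryl delivery. Setting out from 7 and 5, the addition is run in THF at –78 °C without regard to selectivity, giving 9 together with its C7 epimer methyl 4-{[(1R,2S)-1-(3,4-dimethoxyphenyl)-1-hydroxypropan-2-yl]oxy}-3-methoxybenzoate F1. The mixture is oxidised as a whole with Dess–Martin periodinane (CH2Cl2, NaHCO3, 0 °C to rt) to the single ketone methyl 4-{[(2S)-1-(3,4-dimethoxyphenyl)-1-oxopropan-2-yl]oxy}-3-methoxybenzoate F2. This is reduced with the bulky, non-chelating hydride LiBH(s-Bu)3 in THF at –78 °C. Under polar Felkin–Anh control (C8–O bond anti to the incoming hydride, attack past the C8 hydrogen) the (8S) ketone should give the (7S) threo alcohol, and the benzoate is inert under these conditions. The route is rejoined at 9.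

Step 3. The risk is loss of chemoselectivity: over-reduction of the aliphatic ester to the primary alcohol, competing attack on the aryl ester, or epimerisation of the α-aryloxy aldehyde during work-up. The fallback separates chemoselection from the oxidation level. Setting out from 3, NaBH4 in THF–MeOH at 0 °C should reduce only the activated α-aryloxy ester and leave the benzoate, giving methyl 4-{[(2S)-1-hydroxypropan-2-yl]oxy}-3-methoxybenzoate F3. Buffered Dess–Martin periodinane (CH2Cl2, NaHCO3, 0 °C) then oxidises the primary alcohol under non-epimerising conditions. The route is rejoined at 7.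

Step 1. The risk is sluggish coupling of the hindered secondary lactate carbinol, consumption of the alcohol by the azodicarboxylate, and loss of material on separation from the phosphine oxide and hydrazide. The fallback is a two-step sulfonate displacement. Setting out from 2, TsCl, Et3N and cat. DMAP in CH2Cl2 at 0 °C give methyl (2R)-2-{[(4-methylphenyl)sulfonyl]oxy}propanoate F4. The phenoxide of 1 (K2CO3, MeCN, 60 °C) then displaces the tosylate by SN2 with the same inversion. The route is rejoined at 3.

**Further compounds**
F1 | step 4 | methyl 4-{[(1R,2S)-1-(3,4-dimethoxyphenyl)-1-hydroxypropan-2-yl]oxy}-3-methoxybenzoate | COC(=O)c1ccc(O[C@@H](C)[C@H](O)c2ccc(OC)c(OC)c2)c(OC)c1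
F2 | step 4 | methyl 4-{[(2S)-1-(3,4-dimethoxyphenyl)-1-oxopropan-2-yl]oxy}-3-methoxybenzoate | COC(=O)c1ccc(O[C@@H](C)C(=O)c2ccc(OC)c(OC)c2)c(OC)c1
F3 | step 3 | methyl 4-{[(2S)-1-hydroxypropan-2-yl]oxy}-3-methoxybenzoate | COC(=O)c1ccc(O[C@@H](C)CO)c(OC)c1
F4 | step 1 | methyl (2R)-2-{[(4-methylphenyl)sulfonyl]oxy}propanoate | C[C@@H](OS(=O)(=O)c1ccc(C)cc1)C(=O)OC
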